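**What stayed.** At their last readings, electrophile and product together held 99.0% of the charge in the south-east run and 99.0% in the south-west run. So I took the electrophile lost as electrophile turned into product, and I read that loss as a decay.

common to all: electrophile 0.25 M (fed, over 12 min)
- south-east: nucleophile 0.13 M; protic impurity 0.050 M; run made earlier
- south-west: nucleophile 0.20 M; protic impurity 0.050 M; run made earlier
- flask: nucleophile 0.263 M; protic impurity 0.0500 M; time 50 min

- south-east (time / min: electrophile / %, product / %): 2.00: 17, 1; 6.00: 47, 2; 12.0: 95, 3; 15.0: 91, 8; 25.0: 90, 11; 30.0: 89, 9; 40.0: 85, 14
- south-west (time / min: electrophile / %, product / %): 3.00: 27, 0; 5.00: 39, 4; 8.00: 63, 5; 12.0: 93, 9; 15.0: 89, 13; 25.0: 84, 18; 40.0: 76, 23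

(scatter of a reading: 2 percentage points)

- the largest share of what was charged as electrophile, at 50 min belongs to (electrophile / product)
- the largest share itself, whichever of these holds it, in percent of the electrophile charged

- percentages count the whole charge, also what has not yet gone in

**Main step.** From the end of the feed to the last reading, the logarithm of the electrophile fell by 0.00397 min⁻¹ in the south-east run and 0.00721 min⁻¹ in the south-west run, a reading ratio of 1.82. Dividing their sum by the summed nucleophile excess over impurity gave 0.0486 M⁻¹ min⁻¹. With the flask's nucleophile counted as charged, the lifetime was 78.2 min, which left 52.8% of the electrophile.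

**Adding impurity.** The charges of nucleophile stand in the ratio 1.54, but their excesses over impurity stand at 1.88, nearer the reading. So I used the electrophile's apparent lifetime, the inverse of this constant times c(nucleophile) minus c(protic impurity). For the flask it was 96.6 min, which left 59.6%.

**Adding feed.** Counting the electrophile from the middle of the feed shortened its exposure to 44.0 min. I therefore expected 63.4% electrophile, still ahead of product. The forecast named electrophile at 65%, assuming that “the impurity quickly destroys an equal amount of nucleophile”.

**The result.** The flask gave electrophile at 66.1%, with product at 33.9%. Nucleophile left, 17% of its charge, was less than electrophile left, 66%.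

    electrophile + nucleophile → acid set free + product (k = 0.00152 M⁻¹ s⁻¹)
    nucleophile + acid set free ⇌ protonated nucleophile, settled at all times (K = 1600 M⁻¹)
    nucleophile + protic impurity → quenched reagent (k = 0.0168 M⁻¹ s⁻¹)

The flask had run 0.456 lifetimes. Over 500 min, the same count gives 5.12 lifetimes and 0.600%, yet the flask then held 51.6%. So the count came near at 50 min but not at 500 min.

**Second flask.** With 0.66 M nucleophile, the lifetime became 33.7 min, which left 27.1% electrophile. The computed flask held 24.7% electrophile, and product held most, at 75.3%.

The runs are calculated with made-up constants; the scatter is artificial.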